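**Retrosynthetic overview**

1. Locants (own numbering): ring A = C1–C5 (C1 sp2, C4 carries methyl C21); ring B = C1, C5–C11 (C8 methyl C22, C11 methyl C20); ring C = C9, C10, C12–C15 (C10 carbinol, C13 carries carboxyl C19); ring D = C13, C14, C16–C18 (C18 isopropyl).
2. Acid 29 ⇐ methyl ester 28 ⇐ ring A closed last through the C1–C2 bond. The enabling feature is the tertiary allylic alcohol array C10(OH)–C11(C20)=C1 joining rings B and C: its 1,3-transposed allylic sulfoxide (S on C1, C11=C10) turns the vinylic carbon C1 into a carbanion that alkylates the C2 tosylate, and the reverse [2,3]-shift returns the C11=C1 alkene and the C10 carbinol.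
3. Sulfoxide 25 ⇐ BCD allylic alcohol 23 ⇐ ring B by RCM (C11=C1) ⇐ lactone 19, whose δ-lactone carries C1–C5 with oxygen in place of the C1–C2 bond (temporary ring, opened in step 14) ⇐ C5–C6 alkylation of lactone 18 with iodide 16.
4. Iodide 16 ⇐ CD ketone 11 by Claisen rearrangement (C9, C8), isopropenyl addition (C10) and hydrozirconation–iodination.
5. Ketone 11 ⇐ Diels–Alder (ring C), Rh-catalysed conjugate alkenylation (C14), enolate allylation (C13), RCM (ring D), hydrogenation (C18). Rings are formed in the order C, D, B, A.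

Key step: step 18

Remark: boronate 5 is taken as a purchasable reagent (otherwise one step from 3-methylbut-1-yne by Markovnikov hydroboration).

**Route**

Step 1
Reactants: 1 (E)-1-methoxy-3-(trimethylsilyloxy)buta-1,3-diene; 2 methyl acrylate
Product: 4 methyl 4-oxocyclohex-2-ene-1-carboxylate (racemic), via silyl enol ether cycloadduct 3 (not isolated)
Conditions: toluene, 80 °C; then 0.1 M HCl, THF, 0 °C
Reagents that add atoms: none
Why: The Diels–Alder reaction of the 1-alkoxy-3-silyloxy diene with the acrylate is "para"-regioselective and acidic work-up with loss of methanol gives the 4-carbomethoxy enone, whose labile C13 centre needs no control because it is erased in step 4.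

Step 2
Reactants: 4 methyl 4-oxocyclohex-2-ene-1-carboxylate; 5 4,4,5,5-tetramethyl-2-(3-methylbut-1-en-2-yl)-1,3,2-dioxaborolane
Product: 6 methyl (2R)-2-(3-methylbut-1-en-2-yl)-4-oxocyclohexane-1-carboxylate (both C1 epimers)
Conditions: [Rh(OH)((S)-BINAP)]2 (3 mol %), KOH (0.2 equiv), dioxane/H2O 10:1, 40 °C
Reagents that add atoms: none
Why: In this Hayashi–Miyaura asymmetric 1,4-addition the (S)-BINAP catalyst should select the enone face as it does for cyclohex-2-enone and so set C14, while the acidic C13–H equilibrates under the basic conditions so that both enantiomers of 4 converge on the same C14 configuration.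

Step 3
Reactants: 6 methyl (2R)-2-(3-methylbut-1-en-2-yl)-4-oxocyclohexane-1-carboxylate
Product: 7 methyl (7R)-7-(3-methylbut-1-en-2-yl)-1,4-dioxaspiro[4.5]decane-8-carboxylate (both C8 epimers)
Conditions: (TMSOCH2)2, TMSOTf (2 mol %), CH2Cl2, −78 → −20 °C
Reagents that add atoms: 1,2-bis(trimethylsilyloxy)ethane, C[Si](C)(C)OCCO[Si](C)(C)C
Why: Silyl-mediated ketalisation protects the ketone under aprotic conditions that should leave the 1,1-disubstituted alkene in place.

Step 4
Reactants: 7 methyl (7R)-7-(3-methylbut-1-en-2-yl)-1,4-dioxaspiro[4.5]decane-8-carboxylate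
Product: 8 methyl (7S,8R)-7-(3-methylbut-1-en-2-yl)-8-(prop-2-en-1-yl)-1,4-dioxaspiro[4.5]decane-8-carboxylate
Conditions: LDA, THF, −78 °C; allyl bromide, DMPU, −78 → −30 °C
Reagents that add atoms: allyl bromide, C=CCBr
Why: In this ester enolate alkylation the electrophile should enter anti to the neighbouring C14 alkenyl group (axial in the exocyclic enolate to avoid allylic strain), which sets the quaternary C13 with allyl trans to the alkenyl group as the trans ring fusion requires.

Step 5
Reactants: 8 methyl (7S,8R)-7-(3-methylbut-1-en-2-yl)-8-(prop-2-en-1-yl)-1,4-dioxaspiro[4.5]decane-8-carboxylate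
Product: 9 methyl (3a'S,7a'R)-3'-(propan-2-yl)-1',3a',4',6',7',7a'-hexahydrospiro[1,3-dioxolane-2,5'-indene]-7a'-carboxylate
Conditions: second-generation Grubbs catalyst (5 mol %), CH2Cl2, 40 °C
Reagents that add atoms: none
Why: Ring-closing metathesis of the trans-disposed allyl and 1,1-disubstituted alkenyl groups should close ring D as a trans-fused cyclopentene without creating a stereocentre.

Step 6
Reactants: 9 methyl (3a'S,7a'R)-3'-(propan-2-yl)-1',3a',4',6',7',7a'-hexahydrospiro[1,3-dioxolane-2,5'-indene]-7a'-carboxylate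
Product: 10 methyl (3'R,3a'S,7a'S)-3'-(propan-2-yl)octahydrospiro[1,3-dioxolane-2,5'-indene]-7a'-carboxylate
Conditions: H2 (3 atm), PtO2, EtOAc, 25 °C
Reagents that add atoms: none
Why: Heterogeneous hydrogenation should occur on the face of ring D opposite the axial angular ester (as for ring D alkenes of trans-hydrindane steroids), which places the C18 hydrogen cis to C14–H and the isopropyl group cis to the ester.

Step 7
Reactants: 10 methyl (3'R,3a'S,7a'S)-3'-(propan-2-yl)octahydrospiro[1,3-dioxolane-2,5'-indene]-7a'-carboxylate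
Product: 11 methyl (3R,3aS,7aS)-5-oxo-3-(propan-2-yl)octahydro-1H-indene-7a-carboxylate
Conditions: 1 M HCl, THF, 25 °C
Reagents that add atoms: water, O
Why: Acidic hydrolysis of the dioxolane frees the C10 ketone, which has no epimerisable stereocentre next to it.

Step 8
Reactants: 11 methyl (3R,3aS,7aS)-5-oxo-3-(propan-2-yl)octahydro-1H-indene-7a-carboxylate
Product: 13 methyl (3R,3aS,6R,7aS)-6-[(2S)-but-3-en-2-yl]-5-oxo-3-(propan-2-yl)octahydro-1H-indene-7a-carboxylate, via crotyl enol ether 12 (not isolated)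
Conditions: (E)-but-2-en-1-ol (6 equiv), TsOH (2 mol %), toluene, Dean–Stark, 110 °C; then xylene, 140 °C
Reagents that add atoms: (E)-but-2-en-1-ol, C/C=C/CO
Why: The trans-fused ketone should form its enol ether toward C9 (away from the ring fusion, as 3-keto-5α-steroids do) and the Claisen rearrangement through a chair transition state on the face opposite the axial ester should set C9 (equatorial chain) and, from the E alkene, C8.

Step 9
Reactants: 13 methyl (3R,3aS,6R,7aS)-6-[(2S)-but-3-en-2-yl]-5-oxo-3-(propan-2-yl)octahydro-1H-indene-7a-carboxylate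
Product: 14 methyl (3R,3aS,5R,6R,7aS)-6-[(2S)-but-3-en-2-yl]-5-hydroxy-3-(propan-2-yl)-5-(prop-1-en-2-yl)octahydro-1H-indene-7a-carboxylate
Conditions: isopropenylmagnesium bromide, CeCl3, THF, −78 °C
Reagents that add atoms: isopropenylmagnesium bromide, C=C(C)[Mg]Br
Why: Organocerium 1,2-addition avoids enolisation and equatorial attack trans to the C9 chain should give the axial alcohol shown, although the C10 configuration is not critical because it is erased in step 17 and set again in step 18.

Step 10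
Reactants: 14 methyl (3R,3aS,5R,6R,7aS)-6-[(2S)-but-3-en-2-yl]-5-hydroxy-3-(propan-2-yl)-5-(prop-1-en-2-yl)octahydro-1H-indene-7a-carboxylate
Product: 16 methyl (3R,3aS,5R,6R,7aS)-5-hydroxy-6-[(2S)-4-iodobutan-2-yl]-3-(propan-2-yl)-5-(prop-1-en-2-yl)octahydro-1H-indene-7a-carboxylate, via alkylzirconocene chloride 15 (not isolated)
Conditions: Cp2Zr(H)Cl (2.5 equiv), THF, 25 °C; then I2, 0 °C
Reagents that add atoms: iodine, II
Why: Hydrozirconation should select the monosubstituted alkene over the hindered 1,1-disubstituted one and place zirconium on the terminal carbon C6, and iodinolysis then gives the primary iodide (one equivalent of hydride is consumed by the hydroxyl).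

Step 11
Reactants: 17 5,6-dihydro-2H-pyran-2-one
Product: 18 (4R)-4-methyloxan-2-one
Conditions: MeMgBr, CuBr·SMe2 (5 mol %), chiral ferrocenyl diphosphine of the Josiphos type (enantiomer that gives the 4R lactone), t-BuOMe, −75 °C
Reagents that add atoms: methylmagnesium bromide, C[Mg]Br
Why: Copper-catalysed asymmetric conjugate addition of the Grignard reagent to the unsaturated lactone should set C4 under ligand control.

Step 12
Reactants: 16 methyl (3R,3aS,5R,6R,7aS)-5-hydroxy-6-[(2S)-4-iodobutan-2-yl]-3-(propan-2-yl)-5-(prop-1-en-2-yl)octahydro-1H-indene-7a-carboxylate; 18 (4R)-4-methyloxan-2-one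
Product: 19 methyl (3R,3aS,5R,6R,7aS)-5-hydroxy-6-{(2S)-4-[(3S,4R)-4-methyl-2-oxooxan-3-yl]butan-2-yl}-3-(propan-2-yl)-5-(prop-1-en-2-yl)octahydro-1H-indene-7a-carboxylate
Conditions: 18 (3 equiv), LDA (2.9 equiv), THF, −78 °C; then 16, HMPA, −78 → −30 °C
Reagents that add atoms: none
Why: Alkylation of the δ-lactone enolate anti to the neighbouring C4 methyl group should give the trans-3,4-disubstituted lactone and so set C5, the excess enolate also deprotonating the tertiary hydroxyl.

Step 13
Reactants: 19 methyl (3R,3aS,5R,6R,7aS)-5-hydroxy-6-{(2S)-4-[(3S,4R)-4-methyl-2-oxooxan-3-yl]butan-2-yl}-3-(propan-2-yl)-5-(prop-1-en-2-yl)octahydro-1H-indene-7a-carboxylate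
Product: 20 methyl (3R,3aS,5R,6R,7aS)-5-hydroxy-6-{(2S)-4-[(3S,4R)-2-hydroxy-4-methyloxan-3-yl]butan-2-yl}-3-(propan-2-yl)-5-(prop-1-en-2-yl)octahydro-1H-indene-7a-carboxylate (anomers)
Conditions: DIBAL-H (2.2 equiv), CH2Cl2, −78 °C
Reagents that add atoms: none
Why: At −78 °C DIBAL-H should reduce the lactone to the lactol much faster than it attacks the neopentyl angular methyl ester, and no stereocentre is touched.

Step 14
Reactants: 20 methyl (3R,3aS,5R,6R,7aS)-5-hydroxy-6-{(2S)-4-[(3S,4R)-2-hydroxy-4-methyloxan-3-yl]butan-2-yl}-3-(propan-2-yl)-5-(prop-1-en-2-yl)octahydro-1H-indene-7a-carboxylate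
Product: 21 methyl (3R,3aS,5R,6R,7aS)-6-[(2S,5R,6R)-5-ethenyl-8-hydroxy-6-methyloctan-2-yl]-5-hydroxy-3-(propan-2-yl)-5-(prop-1-en-2-yl)octahydro-1H-indene-7a-carboxylate
Conditions: Ph3PCH3Br, KOtBu, THF, 0 °C
Reagents that add atoms: methyltriphenylphosphonium bromide, C[P+](c1ccccc1)(c1ccccc1)c1ccccc1.[Br-]
Why: Wittig methylenation of the open hydroxy aldehyde form of the lactol should give the C1 vinyl group and free the C2 alcohol, the non-stabilised ylide adding faster than it epimerises C5.

Step 15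
Reactants: 21 methyl (3R,3aS,5R,6R,7aS)-6-[(2S,5R,6R)-5-ethenyl-8-hydroxy-6-methyloctan-2-yl]-5-hydroxy-3-(propan-2-yl)-5-(prop-1-en-2-yl)octahydro-1H-indene-7a-carboxylate
Product: 22 BCD-tricyclic diol: methyl ester with (Z)-C11=C1 alkene (C1–H), C10 tertiary alcohol and C5 bearing the (2R)-4-hydroxybutan-2-yl chain (configurations 4R,5S,8S,9R,10R,13S,14S,18R)
Conditions: second-generation Hoveyda–Grubbs catalyst (10 mol %), toluene (2 mM), 80 °C
Reagents that add atoms: none
Why: Ring-closing metathesis of the vinyl and isopropenyl groups should form ring B with the ring-enforced Z trisubstituted alkene, helped by the trans-diequatorial arms on ring C and the free allylic hydroxyl.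

Step 16
Reactants: 22 BCD-tricyclic diol
Product: 23 BCD-tricyclic allylic alcohol with the side-chain C2 primary tosylate
Conditions: TsCl, pyridine, DMAP (cat.), CH2Cl2, 0 °C
Reagents that add atoms: p-toluenesulfonyl chloride, Cc1ccc(cc1)S(Cl)(=O)=O
Why: The primary alcohol should be sulfonylated selectively over the hindered tertiary allylic alcohol.

Step 17
Reactants: 23 BCD-tricyclic allylic alcohol tosylate
Product: 25 BCD-tricyclic allylic sulfoxide: C1 (S)-phenylsulfinyl (sulfur on the face of C5–H; epimers at sulfur) and tetrasubstituted C11=C10 alkene, via sulfenate ester 24 (not isolated)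
Conditions: n-BuLi, THF, −78 °C; PhSCl, −78 → 0 °C
Reagents that add atoms: benzenesulfenyl chloride, ClSc1ccccc1
Why: O-Sulfenylation followed by the Mislow–Evans [2,3]-sigmatropic rearrangement (sulfenate to sulfoxide) should move the heteroatom suprafacially from C10 to C1 and the alkene to C11=C10, so that C1 carries an acidifying sulfinyl group.

Step 18
Reactants: 25 BCD-tricyclic allylic sulfoxide
Product: 28 methyl ester of sesterfisheric acid, via tetracyclic allylic sulfoxide 26 (not isolated), via sulfenate ester 27 (not isolated)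
Conditions: LDA (1.3 equiv), THF/HMPA, −78 → −30 °C; then Et2NH (10 equiv), MeOH, 25 → 40 °C
Reagents that add atoms: none
Why: LDA removes the C1 hydrogen, which is both allylic and α to sulfur, the sulfinyl-stabilised allyl anion alkylates the primary C2 tosylate at C1 (5-exo-tet closure of ring A, the C11=C10 π-system staying outside the forming ring), and the quaternary sulfoxide 26 equilibrates by [2,3]-shift with sulfenate 27, which diethylamine cleaves at sulfur to give the C10 alcohol and the C11=C1 alkene. The closest known reaction type is the alkylation of allylic sulfoxide anions followed by Mislow–Evans rearrangement, which uses an allylic alcohol as a hydroxy-vinyl anion equivalent. Attack at C1 rather than at C10 is secured by ring size, because C10 attack would need a bridged seven-membered ring. The cis-cyclooctene constraint holds C5 cisoid on the allyl anion, so C2, tethered through C4–C3 on one face of C5, can reach only that face of C1 and sulfur is left cis to C5–H. The suprafacial shift then delivers oxygen to the same face of C10, so the C10 configuration (hydroxyl trans to C9–H) is relayed from C5 whatever the C10 configuration of 23 was. The step needs C-alkylation to outrun elimination of the tosylate, which the soft carbanion, the five-membered transition state and the low temperature should secure.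

Step 19
Reactants: 28 methyl ester of sesterfisheric acid
Product: 29 sesterfisheric acid
Conditions: n-PrSLi, HMPA, 25 °C; then dilute HCl to pH 4, 0 °C
Reagents that add atoms: none
Why: SN2 demethylation by the thiolate should cleave the hindered angular methyl ester without putting basic or acidic stress on the tertiary allylic alcohol.

**Compound list**

1 | (E)-1-methoxy-3-(trimethylsilyloxy)buta-1,3-diene | CO/C=C/C(=C)O[Si](C)(C)C | starting material
2 | methyl acrylate | C=CC(=O)OC | starting material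
3 | methyl 2-methoxy-4-(trimethylsilyloxy)cyclohex-3-ene-1-carboxylate (racemic cycloadduct) | COC(=O)C1CCC(O[Si](C)(C)C)=CC1OC | intermediate
4 | methyl 4-oxocyclohex-2-ene-1-carboxylate (racemic) | COC(=O)C1CCC(=O)C=C1 | intermediate
5 | 4,4,5,5-tetramethyl-2-(3-methylbut-1-en-2-yl)-1,3,2-dioxaborolane | C=C(C(C)C)B1OC(C)(C)C(C)(C)O1 | starting material
6 | methyl (2R)-2-(3-methylbut-1-en-2-yl)-4-oxocyclohexane-1-carboxylate (C1 epimers) | O=C1CCC(C(=O)OC)[C@@H](C1)C(=C)C(C)C | intermediate
7 | methyl (7R)-7-(3-methylbut-1-en-2-yl)-1,4-dioxaspiro[4.5]decane-8-carboxylate (C8 epimers) | C1COC2(O1)CCC(C(=O)OC)[C@@H](C2)C(=C)C(C)C | intermediate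
8 | methyl (7S,8R)-7-(3-methylbut-1-en-2-yl)-8-(prop-2-en-1-yl)-1,4-dioxaspiro[4.5]decane-8-carboxylate | C1COC2(O1)CC[C@](CC=C)(C(=O)OC)[C@@H](C2)C(=C)C(C)C | intermediate
9 | methyl (3a'S,7a'R)-3'-(propan-2-yl)-1',3a',4',6',7',7a'-hexahydrospiro[1,3-dioxolane-2,5'-indene]-7a'-carboxylate | C1COC2(O1)CC[C@@]3(C(=O)OC)CC=C(C(C)C)[C@@H]3C2 | intermediate
10 | methyl (3'R,3a'S,7a'S)-3'-(propan-2-yl)octahydrospiro[1,3-dioxolane-2,5'-indene]-7a'-carboxylate | C1COC2(O1)CC[C@@]3(C(=O)OC)CC[C@H](C(C)C)[C@@H]3C2 | intermediate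
11 | methyl (3R,3aS,7aS)-5-oxo-3-(propan-2-yl)octahydro-1H-indene-7a-carboxylate (CD ketone) | O=C1CC[C@@]2(C(=O)OC)CC[C@H](C(C)C)[C@@H]2C1 | intermediate
12 | methyl (3R,3aS,7aS)-5-[(2E)-but-2-en-1-yloxy]-3-(propan-2-yl)-2,3,3a,4,7,7a-hexahydro-1H-indene-7a-carboxylate | C/C=C/COC1=CC[C@@]2(C(=O)OC)CC[C@H](C(C)C)[C@@H]2C1 | intermediate
13 | methyl (3R,3aS,6R,7aS)-6-[(2S)-but-3-en-2-yl]-5-oxo-3-(propan-2-yl)octahydro-1H-indene-7a-carboxylate | C=C[C@H](C)[C@H]1C[C@@]2(C(=O)OC)CC[C@H](C(C)C)[C@@H]2CC1=O | intermediate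
14 | methyl (3R,3aS,5R,6R,7aS)-6-[(2S)-but-3-en-2-yl]-5-hydroxy-3-(propan-2-yl)-5-(prop-1-en-2-yl)octahydro-1H-indene-7a-carboxylate | C=C[C@H](C)[C@H]1C[C@@]2(C(=O)OC)CC[C@H](C(C)C)[C@@H]2C[C@]1(O)C(C)=C | intermediate
15 | chlorobis(cyclopentadienyl)zirconium alkyl from 14 (zirconium on the terminal side-chain carbon C6; hydroxyl drawn free) | Cl[Zr](C4C=CC=C4)(C5C=CC=C5)CC[C@H](C)[C@H]1C[C@@]2(C(=O)OC)CC[C@H](C(C)C)[C@@H]2C[C@]1(O)C(C)=C | intermediate
16 | methyl (3R,3aS,5R,6R,7aS)-5-hydroxy-6-[(2S)-4-iodobutan-2-yl]-3-(propan-2-yl)-5-(prop-1-en-2-yl)octahydro-1H-indene-7a-carboxylate | ICC[C@H](C)[C@H]1C[C@@]2(C(=O)OC)CC[C@H](C(C)C)[C@@H]2C[C@]1(O)C(C)=C | intermediate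
17 | 5,6-dihydro-2H-pyran-2-one | O=C1C=CCCO1 | starting material
18 | (4R)-4-methyloxan-2-one | O=C1C[C@H](C)CCO1 | intermediate
19 | methyl (3R,3aS,5R,6R,7aS)-5-hydroxy-6-{(2S)-4-[(3S,4R)-4-methyl-2-oxooxan-3-yl]butan-2-yl}-3-(propan-2-yl)-5-(prop-1-en-2-yl)octahydro-1H-indene-7a-carboxylate | O=C1OCC[C@@H](C)[C@@H]1CC[C@H](C)[C@H]2C[C@@]3(C(=O)OC)CC[C@H](C(C)C)[C@@H]3C[C@]2(O)C(C)=C | intermediate
20 | methyl (3R,3aS,5R,6R,7aS)-5-hydroxy-6-{(2S)-4-[(3S,4R)-2-hydroxy-4-methyloxan-3-yl]butan-2-yl}-3-(propan-2-yl)-5-(prop-1-en-2-yl)octahydro-1H-indene-7a-carboxylate (anomers) | OC1OCC[C@@H](C)[C@@H]1CC[C@H](C)[C@H]2C[C@@]3(C(=O)OC)CC[C@H](C(C)C)[C@@H]3C[C@]2(O)C(C)=C | intermediate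
21 | methyl (3R,3aS,5R,6R,7aS)-6-[(2S,5R,6R)-5-ethenyl-8-hydroxy-6-methyloctan-2-yl]-5-hydroxy-3-(propan-2-yl)-5-(prop-1-en-2-yl)octahydro-1H-indene-7a-carboxylate | OCC[C@@H](C)[C@@H](C=C)CC[C@H](C)[C@H]1C[C@@]2(C(=O)OC)CC[C@H](C(C)C)[C@@H]2C[C@]1(O)C(C)=C | intermediate
22 | BCD-tricyclic diol: methyl ester; (Z)-C11=C1 alkene; C10 tertiary OH; C5 chain (2R)-4-hydroxybutan-2-yl (4R,5S,8S,9R,10R,13S,14S,18R) | C/C1=C/[C@H]([C@H](C)CCO)CC[C@H](C)[C@H]2C[C@@]3(C(=O)OC)CC[C@H](C(C)C)[C@@H]3C[C@]12O | intermediate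
23 | BCD-tricyclic allylic alcohol: as 22 with the C2 primary 4-methylbenzenesulfonate | C/C1=C/[C@H]([C@H](C)CCOS(=O)(=O)c4ccc(C)cc4)CC[C@H](C)[C@H]2C[C@@]3(C(=O)OC)CC[C@H](C(C)C)[C@@H]3C[C@]12O | intermediate
24 | C10 O-phenylsulfenate ester of 23 | C/C1=C/[C@H]([C@H](C)CCOS(=O)(=O)c4ccc(C)cc4)CC[C@H](C)[C@H]2C[C@@]3(C(=O)OC)CC[C@H](C(C)C)[C@@H]3C[C@]12OSc5ccccc5 | intermediate
25 | BCD-tricyclic allylic sulfoxide: C1 (S)-phenylsulfinyl cis to C5–H (epimers at sulfur); C11=C10 alkene; C2 tosylate | C/C1=C2\C[C@H]3[C@@H](C(C)C)CC[C@]3(C(=O)OC)C[C@@H]2[C@@H](C)CC[C@@H]([C@H](C)CCOS(=O)(=O)c4ccc(C)cc4)[C@@H]1S(=O)c5ccccc5 | intermediate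
26 | tetracyclic allylic sulfoxide: ring A closed; quaternary C1 (S) bearing phenylsulfinyl; C11=C10 alkene | C/C1=C2\C[C@H]3[C@@H](C(C)C)CC[C@]3(C(=O)OC)C[C@@H]2[C@@H](C)CC[C@H]4[C@H](C)CC[C@@]14S(=O)c5ccccc5 | intermediate
27 | C10 O-phenylsulfenate ester of 28 | C/C1=C2\CC[C@@H](C)[C@@H]2CC[C@H](C)[C@H]2C[C@@]3(C(=O)OC)CC[C@H](C(C)C)[C@@H]3C[C@]12OSc4ccccc4 | intermediate
28 | methyl ester of sesterfisheric acid | C/C1=C2\CC[C@@H](C)[C@@H]2CC[C@H](C)[C@H]2C[C@@]3(C(=O)OC)CC[C@H](C(C)C)[C@@H]3C[C@]12O | intermediate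
29 | sesterfisheric acid | C/C1=C2\CC[C@@H](C)[C@@H]2CC[C@H](C)[C@H]2C[C@@]3(C(=O)O)CC[C@H](C(C)C)[C@@H]3C[C@]12O | target

**Step count**

Total: 19 steps. Longest linear sequence: 18 steps (steps 1–10 and 12–19, from 1 and 2).

**Steps most likely to fail, with fallbacks**

Step 15 (RCM of ring B). The metathesis may not turn over at the hindered isopropenyl carbinol, or may give oligomers because the eight-membered ring forms slowly. The fallback closes ring B at the unhindered C6=C7 position and brings in the C11=C1 alkene already formed. It sets out from lactone 18 and ketone 13. The zinc enolate of 18 (LiHMDS, ZnCl2) is α-vinylated with vinyl bromide (Pd(dba)2, P(t-Bu)3, low temperature to avoid alkene migration) to the trans (3S,4R)-3-ethenyl-4-methyloxan-2-one F1. DIBAL-H gives the lactol (3S,4R)-3-ethenyl-4-methyloxan-2-ol F2. Stork–Zhao olefination with the ylide made from ethyltriphenylphosphonium iodide, n-BuLi, I2 and NaHMDS gives the Z-iodoalkene (3R,4S,5Z)-4-ethenyl-6-iodo-3-methylhept-5-en-1-ol F3. Iodine–lithium exchange (t-BuLi, 3 equiv) and CeCl3-mediated addition to ketone 13 give the triene diol F4. RCM of its two vinyl groups (second-generation Grubbs catalyst) closes ring B as the cyclooctadiene diol F5. Diimide (potassium azodicarboxylate, AcOH) reduces only the disubstituted C6=C7 alkene and returns to 22.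

Step 18 (key step). Ring closure may lose to elimination of the tosylate or to proton transfer, or it may take place on the other face of the allyl anion, which after the sigmatropic shift would give the C10 epimer. The fallback leaves C10 untouched and closes ring A by a radical Heck-type reaction. It sets out from tosylate 23: NaI in acetone gives the primary iodide F6, and a palladium-catalysed alkyl-Heck cyclisation (Pd(PPh3)4, a zerovalent palladium catalyst, 1,2,2,6,6-pentamethylpiperidine, benzene, CO atmosphere, 110 °C) should give 5-exo attack of the C2 radical on C1 and loss of the C1 hydrogen from the C11 intermediate, returning to 28. Any exocyclic C11=C20 alkene isomer would have to be separated.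

Step 2 (asymmetric conjugate alkenylation). Slow equilibration of the C13 epimers of 4, or substrate control overriding the catalyst, would erode the enantiomeric purity at C14, and the enone ester may aromatise under base. The fallback uses a covalently bound auxiliary. It sets out from 4: ketalisation with ethylene glycol (TsOH, benzene, reflux) moves the alkene into conjugation with the ester and gives methyl 1,4-dioxaspiro[4.5]dec-7-ene-8-carboxylate F7. LiOH gives the acid F8. Oxalyl chloride and then the sodium salt of bornane-10,2-sultam (whichever enantiomer the chelate model assigns to the required C14 face) give the N-enoyl sultam F9. 1,4-Addition of the Grignard reagent from 2-bromo-3-methylbut-1-ene (THF, −78 °C) under auxiliary control gives the adduct F10. NaOMe in MeOH removes the auxiliary and returns to 7.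

**Further compounds**

F1 | step 15 | (3S,4R)-3-ethenyl-4-methyloxan-2-one | O=C1OCC[C@@H](C)[C@@H]1C=C
F2 | step 15 | (3S,4R)-3-ethenyl-4-methyloxan-2-ol (anomers) | OC1OCC[C@@H](C)[C@@H]1C=C
F3 | step 15 | (3R,4S,5Z)-4-ethenyl-6-iodo-3-methylhept-5-en-1-ol | C/C(I)=C/[C@@H](C=C)[C@H](C)CCO
F4 | step 15 | triene diol: adduct of the alkenyllithium from F3 with ketone 13 (Z-C11=C1; vinyl groups on C5 and C8) | C=C[C@H](C)[C@H]1C[C@@]2(C(=O)OC)CC[C@H](C(C)C)[C@@H]2C[C@]1(O)/C(C)=C\[C@@H](C=C)[C@H](C)CCO
F5 | step 15 | BCD-tricyclic diol with an additional (Z)-C6=C7 alkene | C/C1=C/[C@H]([C@H](C)CCO)/C=C\[C@H](C)[C@H]2C[C@@]3(C(=O)OC)CC[C@H](C(C)C)[C@@H]3C[C@]12O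
F6 | step 18 | BCD-tricyclic allylic alcohol with the C2 primary iodide | C/C1=C/[C@H]([C@H](C)CCI)CC[C@H](C)[C@H]2C[C@@]3(C(=O)OC)CC[C@H](C(C)C)[C@@H]3C[C@]12O
F7 | step 2 | methyl 1,4-dioxaspiro[4.5]dec-7-ene-8-carboxylate | COC(=O)C1=CCC2(CC1)OCCO2
F8 | step 2 | 1,4-dioxaspiro[4.5]dec-7-ene-8-carboxylic acid | OC(=O)C1=CCC2(CC1)OCCO2
F9 | step 2 | N-(1,4-dioxaspiro[4.5]dec-7-en-8-ylcarbonyl)bornane-10,2-sultam (one enantiomer; sultam stereochemistry not shown here or in F10) | CC1(C)C2CCC13CS(=O)(=O)N(C(=O)C4=CCC5(CC4)OCCO5)C3C2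
F10 | step 2 | N-{[(7R)-7-(3-methylbut-1-en-2-yl)-1,4-dioxaspiro[4.5]dec-8-yl]carbonyl}bornane-10,2-sultam | CC1(C)C2CCC13CS(=O)(=O)N(C(=O)C4CCC5(OCCO5)C[C@H]4C(=C)C(C)C)C3C2
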